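Two questions stand on this one flask, and both look at the moment when 5.0% of the starting material is converted; call that moment the mark.

- oak: starting material 0.050 M; solid reagent 0.95 equiv; free catalyst 0.05 mol%; the very flask that is asked about, followed so far
- flask: starting material 0.050 M; solid reagent 0.950 equiv; free catalyst 0.05 mol%

oak run (percent of the starting material charged)

| time / d | product / % | starting material / % |
|---|---|---|
| 0.625 | 6 | 61 |
| 1.25 | 14 | 44 |
| 2.00 | 26 | 31 |
| 3.00 | 37 | 19 |
| 4.00 | 49 | 12 |
| 5.00 | 62 | 5 |

(scatter of a reading: 1.5 percentage points)

- factor on the rate of making product when 5.0% of the starting material are converted if free catalyst is charged twice over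
- factor on the rate when 5.0% of the starting material are converted if free catalyst is charged at 0.25 mol% instead

- solid, in amounts per volume of the solution: solid reagent
- at the start none of the solid reagent is in solution
- no earlier run changes the charge of free catalyst; that part of a forecast is a guess

Draw the curve first. In the oak run the first reading gives the starting material an average first-order constant of 0.791 d⁻¹, so I reckon the mark at 0.0649 d, earlier than that reading. Product then climbs in a nearly straight line at 0.128 d⁻¹ of the charge, from 1.25 d to 5.00 d, while starting material falls from 44% to 5%. I read that slope as the pace at which the solid reagent dissolves, with each dissolved portion used as it arrives on this stretch of the line. At this pace the solid reagent, the limiting reagent at 0.950 equiv, lasts 7.42 d, and there the line should bend into a level.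

Now carry one quantity, the mark feed 0.415 mM: the solid reagent dissolved by the mark. My guess, which no run tests, is that the mark comes sooner in proportion to the catalyst. With the catalyst charged twice over, the mark feed then comes to 0.207 mM. I take the rate at the mark to go as catalyst times feed, so I reckon a factor near 1 for both questions.

The forecast differs: 1.9 (1.2 to 2.4) for the doubled charge and 4.5 (1.8 to 6) at 0.25 mol%, holding that “the rate should follow the catalyst roughly first order if catalyst drives the product-forming step”.

The flask gives 1.05 for the doubled charge and 1.06 at 0.25 mol%.

    starting material + free catalyst → free catalyst + open intermediate (k = 0.481 M⁻¹ s⁻¹)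
    free catalyst + open intermediate ⇌ catalyst intermediate (K = 61.2 M⁻¹, k = 1.09 M⁻¹ s⁻¹)
    coupling partner + catalyst intermediate → free catalyst + product (k = 6.47 M⁻¹ s⁻¹)
    solid reagent ⇌ coupling partner, rate k4*(cs4 - [coupling partner]) while solid is left; crystals form when [coupling partner] > cs4 (solubility = 10.0 mM, k = 8.11 × 10⁻⁶ s⁻¹)

As charged, the flask stands at the mark after 0.0528 d, making product at 5.81 × 10⁻⁴ M d⁻¹. At 0.25 mol% the catalyst charge is 5.00 times the first, and on my guess the mark feed, now counted as coupling partner, is reckoned at 0.0830 mM against 0.415 mM, so the reckoned product of catalyst and feed stays the same; the flask's factor on the rate is 1.06.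

(The data were computed for substances that don't exist, and the scatter is random.)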